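C3–C4 and C5–C6 of the 1,2-dioxane are cut together, after a C4=C5 double bond is put back. This leaves a CH=CH unit, supplied as (Z)-Me3SiCH=CHSiMe3, and an acyclic peroxide whose two carbons are ketals. That peroxide is then cut at O1–C6 (hydroperoxide + enol ether), and the enol ether at C6–C1' of the phenyloctyl chain.
Enabling feature: C3 and C6 are both fully substituted carbons on the O1–O2 bridge, so each is a masked methyl ketone that can become a peroxycarbenium ion. C4–C5 carries nothing. The carboxyl carbon stands 1,4 to C3 (levulinic acid pattern), so the acid itself serves as the leaving group on C3 in the form of a temporary γ-lactone ring.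
Forward order: the side chain is joined to a metalated enol ether, the hydroperoxy lactone is made by ozonolysis, and the two are linked through O1–C6. The only ring of the target closes in the key step while the lactone opens, and C4=C5 is reduced last.
Stereochemistry: both quaternary centres arise in the key step under a confined chiral counteranion. The trans-3,6-dimethyl pattern is pseudo-C2-symmetric, so the same (Re) face is needed twice and errors are shed as the separable cis isomer.

Key step: step 5

Assumption: the sense of induction of the chiral anion in step 5 cannot be derived from first principles, so the catalyst is taken as the enantiomer that gives Re-face attack, and the first experiment settles the choice.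

Step 1
Reactants: 1 (8-bromooctyl)benzene; 2 ethyl vinyl ether
Product: 4 2-ethoxy-10-phenyldec-1-ene, via 1-ethoxyvinyllithium 3 (not isolated)
Conditions: 2 (2 equiv), t-BuLi, THF, −78 to 0 °C; then 1, DMPU, −30 to 20 °C; filtration through basic alumina
Reagents that add atoms: none
Why: α-Lithiation of the vinyl ether gives an acyl-anion equivalent whose SN2 alkylation by the primary bromide (alkylation of a metalated enol ether) attaches the whole C6 side chain and leaves C6 at the ketone level as an acid-ionisable enol ether, with no stereocentre formed.

Step 2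
Reactants: 5 4-methylpent-4-enoic acid
Product: 8 5-hydroperoxy-5-methyloxolan-2-one, via primary ozonide 6 (not isolated), via carbonyl oxide 7 (not isolated)
Conditions: O3/O2, CH2Cl2, −78 °C; N2 purge, no reductant; short silica plug, kept as a CH2Cl2 solution and never concentrated to dryness
Reagents that add atoms: ozone, [O-][O+]=O
Why: In this Criegee ozonolysis the primary ozonide of a 1,1-dialkyl alkene places the carbonyl oxide on the more substituted carbon, and the carboxyl group traps it intramolecularly through a five-membered ring faster than formaldehyde recombines, giving the racemic α-acyloxy hydroperoxide.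

Step 3
Reactants: 4 2-ethoxy-10-phenyldec-1-ene; 8 5-hydroperoxy-5-methyloxolan-2-one
Product: 9 5-[(2-ethoxy-10-phenyldecan-2-yl)peroxy]-5-methyloxolan-2-one
Conditions: PPTS (5 mol %), 4 Å sieves, CH2Cl2, 0 °C; Et3N quench
Reagents that add atoms: none
Why: Acid-catalysed Markovnikov addition of a hydroperoxide O–H to a 2-alkoxyalkene (peroxyketalisation, as in masking hydroperoxides with 2-methoxypropene) needs only PPTS because the enol ether is far more basic than the acylal of 8, and the resulting stereoisomer mixture at both ketal carbons is harmless since step 5 planarises both.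

Step 4
Reactants: 10 bis(trimethylsilyl)acetylene
Product: 11 (Z)-1,2-bis(trimethylsilyl)ethene
Conditions: H2 (1 atm), Pd/CaCO3 poisoned with Pb(OAc)2, quinoline, pentane, 20 °C
Reagents that add atoms: none
Why: syn-Semihydrogenation of an alkyne on poisoned palladium delivers both hydrogens to one face, so the two silyl groups end up cis.

Step 5
Reactants: 9 5-[(2-ethoxy-10-phenyldecan-2-yl)peroxy]-5-methyloxolan-2-one; 11 (Z)-1,2-bis(trimethylsilyl)ethene
Product: 14 3-[(3S,6S)-3,6-dimethyl-6-(8-phenyloctyl)-3,6-dihydro-1,2-dioxin-3-yl]propanoic acid, via Z-vinylsilane peroxide 12 (not isolated), via trimethylsilyl ester 13 (not isolated)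
Conditions: 11 (2.5 equiv), IDPi Brønsted acid (imidodiphosphorimidate from two homochiral 3,3'-bis[3,5-bis(trifluoromethyl)phenyl]-BINOL units with P=N–SO2CF3 groups, 5 mol %, enantiomer giving the (3S,6S) product), toluene/CH2Cl2, −78 to −40 °C; Et3N quench; pH 5 citrate buffer; chromatography to remove the cis isomer
Reagents that add atoms: none
Why: Proposed new method: the acid protodesilylates a trace of 11 to give Me3Si+ paired with the chiral anion, this silylates the ethoxy oxygen of 9 and expels EtOSiMe3, the C6 peroxycarbenium ion is attacked by 11 at a silicon-bearing carbon (ipso attack, charge β to silicon), loss of Me3Si+ with retention gives 12, and the released Me3Si+ opens the lactone of 12 at its carbonyl oxygen to the silyl ester and the C3 peroxycarbenium ion, which the remaining C–Si carbon (C4) traps to give 13, so the two silyl groups of 11 carry the chain and end on the two leaving groups. The closest known reaction types are Lewis acid substitution of monoperoxyketals by allylsilanes and silyl enol ethers via peroxycarbenium ions, closure of such ions onto tethered π-nucleophiles to give 1,2-dioxanes, acetal-initiated vinylsilane-terminated cyclisation to dihydropyrans, and ipso acylation of 1,2-bis(silyl)ethenes; new are the twofold use of one peroxide, the intermolecular vinylsilane step and the chiral anion. The 1,2-dioxine ring closes 6-endo-trig at the vinylsilane (C4, C5 and the C3=O2+ unit all lie in the new ring) while the temporary lactone ring opens; the Z geometry lets the ring-closing rotation about C4–C5 bring the C4–Si bond parallel to the empty orbital growing at C5, whereas 5-exo attack through C5 would place the charge on the α-silyl carbon C4, so the β-silicon effect secures the regiochemistry. C6 (first) and C3 (second) are each set by the confined chiral anion, which must tell CH3 from CH2R and direct the nucleophile to the Re face of a Me(RCH2)C=O+–O ion, the task such anions already solve for O-silylated small methyl ketones and aliphatic oxocarbenium ions; the forming ring adds little bias of its own because CH3 and CH2R differ little in size. Since the trans-3,6-dimethyl product is pseudo-C2-symmetric, the same face is needed twice, and one wrong event leads to the cis diastereomer, which chromatography removes, so the enantiomeric purity of 14 should exceed that of either single event (Horeau-type amplification). The step needs desilylation to outrun both O–O heterolysis and capture of the β-silyl cation by the distal peroxide oxygen (formal 3+2 annulation to a 1,2-dioxolane with loss of the other ketal carbon), which is why the far end of 9 is an acylal, a poor electrofuge until it is silylated, why the small Me3Si group is used, and why the run is kept cold and quenched with Et3N; the order of the two ionisations is immaterial because 11 is symmetrical.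

Step 6
Reactants: 14 3-[(3S,6S)-3,6-dimethyl-6-(8-phenyloctyl)-3,6-dihydro-1,2-dioxin-3-yl]propanoic acid
Product: 15 3-[(3R,6S)-3,6-dimethyl-6-(8-phenyloctyl)-1,2-dioxan-3-yl]propanoic acid
Conditions: KO2CN=NCO2K (excess, in portions), AcOH, MeOH/CH2Cl2, 0 to 20 °C
Reagents that add atoms: none
Why: Concerted syn hydrogen transfer from diimide saturates C4=C5 without touching the O–O bond (diimide reduction of unsaturated endoperoxides, as for ascaridole with its two flanking quaternary carbons), and no stereocentre moves, the descriptor at C3 changing from S to R only because the ring branch loses CIP rank.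

Compound list
1 | (8-bromooctyl)benzene | BrCCCCCCCCc1ccccc1 | starting material
2 | ethyl vinyl ether | C=COCC | starting material
3 | 1-ethoxyvinyllithium | [Li]C(=C)OCC | intermediate
4 | 2-ethoxy-10-phenyldec-1-ene | C=C(OCC)CCCCCCCCc1ccccc1 | intermediate
5 | 4-methylpent-4-enoic acid | C=C(C)CCC(=O)O | starting material
6 | 3-(4-methyl-1,2,3-trioxolan-4-yl)propanoic acid (primary ozonide) | CC1(CCC(=O)O)COOO1 | intermediate
7 | 4-oxopentanoic acid O-oxide (carbonyl oxide) | CC(CCC(=O)O)=[O+][O-] | intermediate
8 | 5-hydroperoxy-5-methyloxolan-2-one (racemic) | CC1(OO)CCC(=O)O1 | intermediate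
9 | 5-[(2-ethoxy-10-phenyldecan-2-yl)peroxy]-5-methyloxolan-2-one (all stereoisomers) | CCOC(C)(CCCCCCCCc1ccccc1)OOC1(C)CCC(=O)O1 | intermediate
10 | bis(trimethylsilyl)acetylene | C[Si](C)(C)C#C[Si](C)(C)C | starting material
11 | (Z)-1,2-bis(trimethylsilyl)ethene | C[Si](C)(C)/C=C\[Si](C)(C)C | intermediate
12 | 5-methyl-5-{[(1Z,3S)-3-methyl-11-phenyl-1-(trimethylsilyl)undec-1-en-3-yl]peroxy}oxolan-2-one (lactone carbon both ways) | C[C@](CCCCCCCCc1ccccc1)(/C=C\[Si](C)(C)C)OOC1(C)CCC(=O)O1 | intermediate
13 | trimethylsilyl 3-[(3S,6S)-3,6-dimethyl-6-(8-phenyloctyl)-3,6-dihydro-1,2-dioxin-3-yl]propanoate | C[C@]1(CCCCCCCCc2ccccc2)C=C[C@](C)(CCC(=O)O[Si](C)(C)C)OO1 | intermediate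
14 | 3-[(3S,6S)-3,6-dimethyl-6-(8-phenyloctyl)-3,6-dihydro-1,2-dioxin-3-yl]propanoic acid | C[C@]1(CCCCCCCCc2ccccc2)C=C[C@](C)(CCC(=O)O)OO1 | intermediate
15 | 3-[(3R,6S)-3,6-dimethyl-6-(8-phenyloctyl)-1,2-dioxan-3-yl]propanoic acid | C[C@]1(CCCCCCCCc2ccccc2)CC[C@](C)(CCC(=O)O)OO1 | target

Total step count: 6. Longest linear sequence: 4 (steps 1, 3, 5, 6).

Steps most likely to fail

**Step 5.** Several processes could defeat it:
- Intermolecular attack of the weakly nucleophilic vinylsilane may be slower than O–O heterolysis with alkyl migration.
- The β-silyl cation may be captured by the distal peroxide oxygen.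
- The first substitution may leak to the E-vinylsilane, which closes slowly.
- The doubly allylic C–O bonds of the product may re-ionise.
- The anion may discriminate the two faces poorly.

The fallback uses known chemistry only, sets out from 1 and comes back at 15. Magnesium in THF converts 1 into (8-phenyloctyl)magnesium bromide F1, which adds to propargyl alcohol under CuI catalysis (carbomagnesiation) to give 2-methylidene-10-phenyldecan-1-ol F2. Heating with 2-methoxypropene and a trace of acid forms the allyl isopropenyl ether {9-[(prop-1-en-2-yloxy)methyl]dec-9-en-1-yl}benzene F3. This rearranges in the same flask (Saucy–Marbet variant of the Claisen rearrangement) to 5-methylidene-13-phenyltridecan-2-one F4.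

Catalytic asymmetric Corey–Chaykovsky epoxidation follows, using dimethyloxosulfonium methylide from Me3S(O)I/NaH, LaLi3(binaphthoxide)3 of the appropriate hand and a triarylphosphine oxide additive. It should give (2S)-2-methyl-2-(3-methylidene-11-phenylundecyl)oxirane F5. Mukaiyama–Isayama peroxidation (Co(thd)2 with thd = 2,2,6,6-tetramethylheptane-3,5-dionate, O2, Et3SiH) turns the 1,1-disubstituted alkene into (2S)-2-methyl-2-[3-methyl-11-phenyl-3-(triethylsilylperoxy)undecyl]oxirane F6, as both epimers at the peroxy carbon. TBAF/AcOH frees (2S)-2-(3-hydroperoxy-3-methyl-11-phenylundecyl)-2-methyloxirane F7.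

Camphorsulfonic acid in CH2Cl2 closes F7 by 6-exo opening of the epoxide at its tertiary carbon with inversion. After chromatographic removal of the C6 epimer this gives [(3R,6S)-3,6-dimethyl-6-(8-phenyloctyl)-1,2-dioxan-3-yl]methanol F8. The remaining steps are:
- Dess–Martin oxidation to (3R,6S)-3,6-dimethyl-6-(8-phenyloctyl)-1,2-dioxane-3-carbaldehyde F9.
- Wittig reaction with Ph3P=CHCO2Me to methyl (E)-3-[(3R,6S)-3,6-dimethyl-6-(8-phenyloctyl)-1,2-dioxan-3-yl]prop-2-enoate F10.
- Diimide reduction to methyl 3-[(3R,6S)-3,6-dimethyl-6-(8-phenyloctyl)-1,2-dioxan-3-yl]propanoate F11.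
- Saponification with LiOH in THF/water to 15.

**Step 3.** Possible failures are acid-promoted exchange between peroxyketal partners, hydrolysis of the enol ether by traces of water, or ionisation of the acylal of 8. The fallback sets out from 4 and comes back at 9. The roles of the partners are exchanged and the new bond is made at C3 under basic conditions. Compound 4 takes up anhydrous H2O2 in ether with a trace of acid (Markovnikov perhydration of an enol ether) to give 2-ethoxy-2-hydroperoxy-10-phenyldecane F12. Levulinic acid and SOCl2 give the cyclic pseudo-chloride 5-chloro-5-methyloxolan-2-one F13. F12 then displaces the chloride of F13 in the presence of 2,6-lutidine in CH2Cl2 at −20 °C (pseudo-ester formation) to give 9. This detour needs neither 8 nor step 2.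

**Step 1.** Possible failures are slow SN2 at an unactivated primary bromide, competing E2 elimination or bromine–lithium exchange, and hydrolysis of the enol ether during isolation. The fallback sets out from 1 and comes back at 4. It builds the enol ether by carbonyl methylenation instead of alkylation. (8-Phenyloctyl)magnesium bromide F1, made from 1 and magnesium, is acylated with ethyl chloroformate at −78 °C to give ethyl 9-phenylnonanoate F14. Petasis methylenation (Cp2TiMe2, toluene, 65 °C) then converts the ester carbonyl into the terminal enol ether 4 as a single regioisomer.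

Further compounds
F1 | step 5 | (8-phenyloctyl)magnesium bromide | Br[Mg]CCCCCCCCc1ccccc1
F2 | step 5 | 2-methylidene-10-phenyldecan-1-ol | C=C(CO)CCCCCCCCc1ccccc1
F3 | step 5 | {9-[(prop-1-en-2-yloxy)methyl]dec-9-en-1-yl}benzene | C=C(C)OCC(=C)CCCCCCCCc1ccccc1
F4 | step 5 | 5-methylidene-13-phenyltridecan-2-one | CC(=O)CCC(=C)CCCCCCCCc1ccccc1
F5 | step 5 | (2S)-2-methyl-2-(3-methylidene-11-phenylundecyl)oxirane | C=C(CCCCCCCCc1ccccc1)CC[C@@]1(C)CO1
F6 | step 5 | (2S)-2-methyl-2-[3-methyl-11-phenyl-3-(triethylsilylperoxy)undecyl]oxirane (both epimers at the peroxy carbon) | CC(CCCCCCCCc1ccccc1)(OO[Si](CC)(CC)CC)CC[C@@]1(C)CO1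
F7 | step 5 | (2S)-2-(3-hydroperoxy-3-methyl-11-phenylundecyl)-2-methyloxirane (both epimers at the peroxy carbon) | CC(CCCCCCCCc1ccccc1)(OO)CC[C@@]1(C)CO1
F8 | step 5 | [(3R,6S)-3,6-dimethyl-6-(8-phenyloctyl)-1,2-dioxan-3-yl]methanol | C[C@]1(CCCCCCCCc2ccccc2)CC[C@](C)(CO)OO1
F9 | step 5 | (3R,6S)-3,6-dimethyl-6-(8-phenyloctyl)-1,2-dioxane-3-carbaldehyde | C[C@]1(CCCCCCCCc2ccccc2)CC[C@](C)(C=O)OO1
F10 | step 5 | methyl (E)-3-[(3R,6S)-3,6-dimethyl-6-(8-phenyloctyl)-1,2-dioxan-3-yl]prop-2-enoate | C[C@]1(CCCCCCCCc2ccccc2)CC[C@](C)(/C=C/C(=O)OC)OO1
F11 | step 5 | methyl 3-[(3R,6S)-3,6-dimethyl-6-(8-phenyloctyl)-1,2-dioxan-3-yl]propanoate | C[C@]1(CCCCCCCCc2ccccc2)CC[C@](C)(CCC(=O)OC)OO1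
F12 | step 3 | 2-ethoxy-2-hydroperoxy-10-phenyldecane (racemic) | CCOC(C)(CCCCCCCCc1ccccc1)OO
F13 | step 3 | 5-chloro-5-methyloxolan-2-one (racemic) | CC1(Cl)CCC(=O)O1
F14 | step 1 | ethyl 9-phenylnonanoate | CCOC(=O)CCCCCCCCc1ccccc1
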